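**Plan**

1. Ring numbering used throughout: C1 carries the aroyl group, C2 is CH2, C3=C4 is the ring alkene with the 4-methylpent-3-enyl chain on C4, C5 is CH2 and C6 carries phenyl.
2. Retrosynthesis: the exocyclic C1–C(=O)Ar bond is cut first (aldol onto a ketone held temporarily at C2), then the two ring bonds C2–C3 and C4–C5.
3. Enabling feature: C3=C4 with its chain maps onto a terminal alkyne, supplied from 5-bromo-2-methylpent-2-ene as 6-methylhept-5-en-1-yne. C6 with its flanking methylenes C1 and C5 plus a carbonyl at C2 is the four-membered ring of prochiral 3-phenylcyclobutanone, so inserting the alkyne into one acyl–CH2 bond gives the six-membered ring.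
4. Forward: the cyclohexenone (the only ring to be made) arises in the nickel step; the MOM-protected aryl aldehyde is then joined at C1, the C2 oxygen is removed through an allylic acetate, the carbinol is oxidised and the phenols are released.
5. Stereochemistry: C6 comes from the ligand-controlled choice between the two enantiotopic acyl–CH2 bonds. C1 comes from aldol addition anti to the neighbouring phenyl group (trans), which is also the more stable arrangement once C1 is α to the aryl ketone.

Key step: step 2

Assumption: the sense of induction of the chiral phosphoramidite in step 2 cannot be predicted reliably, so the ligand antipode that delivers the (5R)-enone is taken.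

**Step 1**
Reactants: 1 5-bromo-2-methylpent-2-ene
Product: 2 6-methylhept-5-en-1-yne
Conditions: LiC≡CH·H2N(CH2)2NH2, DMSO, 10 °C → rt
Reagents that add atoms: lithium acetylide ethylenediamine complex, [Li]C#C.NCCN
Why: SN2 alkylation of an acetylide by a primary bromide in DMSO (standard terminal alkyne synthesis) should give the alkyne, the diamine complex favouring monoalkylation and the trisubstituted alkene remaining a spectator.

**Step 2**
Reactants: 3 3-phenylcyclobutanone; 2 6-methylhept-5-en-1-yne
Product: 4 (5R)-3-(4-methylpent-3-en-1-yl)-5-phenylcyclohex-2-en-1-one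
Conditions: Ni(cod)2 (10 mol%), BINOL N,N-bis(1-phenylethyl)phosphoramidite (12 mol%, diastereomer with the axis unlike both benzylic centres, antipode that gives 4), toluene, 60 °C, slow addition of 2 (syringe pump)
Reagents that add atoms: none
Why: Proposed new method: the zerovalent nickel–phosphoramidite complex should couple the strained ketone carbonyl of 3 with alkyne 2 by oxidative cyclisation to a spiro oxanickelacyclopentene in which the carbonyl carbon is bonded to the unsubstituted alkyne terminus (C2–C3), after which strain-releasing β-carbon elimination cleaves one acyl–CH2 bond to a seven-membered nickelacycle and C–C reductive elimination forms C4–C5. The closest known reaction type is the nickel-catalysed intermolecular insertion of internal alkynes into 3-substituted cyclobutanones, with ligand-controlled desymmetrisation known for 3,3-disubstituted ketones; a terminal alkyne with a 3-monosubstituted ketone has not been shown. The six-membered ring closes by reductive elimination from the seven-membered nickelacycle, a formal [4+2] ring expansion in which the four ring carbons of 3 and the two alkyne carbons become the cyclohexenone. The only stereocentre, C6 (5R in 4), is never touched; its configuration is fixed by the chiral ligand, which decides which of the two enantiotopic CH2 groups migrates to nickel in the β-carbon elimination. The step needs regioselectivity for the chain at C4, secured by the size difference between H and the alkyl chain at the two alkyne termini (the substituted carbon stays on nickel, away from the spiro centre), and chemoselectivity for cross-coupling over alkyne oligomerisation, secured by the high carbonyl reactivity of the strained ketone and a low alkyne concentration. The trisubstituted alkene of 2 is too hindered to compete for nickel.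

**Step 3**
Reactants: 5 2,4-dihydroxy-6-methoxybenzaldehyde
Product: 6 2-methoxy-4,6-bis(methoxymethoxy)benzaldehyde
Conditions: MOMCl, i-Pr2NEt, CH2Cl2, 0 °C → reflux
Reagents that add atoms: chloromethyl methyl ether, COCCl
Why: O-alkylation of both phenols with the chloromethyl ether (MOM protection) should proceed with excess reagent and warming, which overcome the hydrogen bond of the ortho hydroxyl to the formyl group.

**Step 4**
Reactants: 4 (5R)-3-(4-methylpent-3-en-1-yl)-5-phenylcyclohex-2-en-1-one; 6 2-methoxy-4,6-bis(methoxymethoxy)benzaldehyde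
Product: 8 (5R,6R)-6-{hydroxy[2-methoxy-4,6-bis(methoxymethoxy)phenyl]methyl}-3-(4-methylpent-3-en-1-yl)-5-phenylcyclohex-2-en-1-one, via lithium dienolate 7 (not isolated)
Conditions: LDA, THF, −78 °C; then 6, −78 °C; sat. aq. NH4Cl at −78 °C
Reagents that add atoms: none
Why: LDA at −78 °C should remove the α′ proton (ring C1–H) kinetically to give the cross-conjugated dienolate, whose aldol addition to the non-enolisable aldehyde should occur on the face opposite the adjacent phenyl group and so set C1 trans to C6 (kinetic enolate aldol addition; the carbinol centre forms as a mixture and is oxidised later).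

**Step 5**
Reactants: 8 (5R,6R)-6-{hydroxy[2-methoxy-4,6-bis(methoxymethoxy)phenyl]methyl}-3-(4-methylpent-3-en-1-yl)-5-phenylcyclohex-2-en-1-one
Product: 9 (5R,6R)-6-{[tert-butyl(dimethyl)silyl]oxy[2-methoxy-4,6-bis(methoxymethoxy)phenyl]methyl}-3-(4-methylpent-3-en-1-yl)-5-phenylcyclohex-2-en-1-one
Conditions: TBSOTf, 2,6-lutidine, CH2Cl2, −78 °C
Reagents that add atoms: tert-butyldimethylsilyl trifluoromethanesulfonate, CC(C)(C)[Si](C)(C)OS(=O)(=O)C(F)(F)F
Why: Silylation of a hindered secondary alcohol with a silyl triflate and a non-nucleophilic base (standard TBS protection) should block retro-aldol cleavage and distinguish this oxygen from the one to be removed.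

**Step 6**
Reactants: 9 (5R,6R)-6-{[tert-butyl(dimethyl)silyl]oxy[2-methoxy-4,6-bis(methoxymethoxy)phenyl]methyl}-3-(4-methylpent-3-en-1-yl)-5-phenylcyclohex-2-en-1-one
Product: 10 (5R,6S)-6-{[tert-butyl(dimethyl)silyl]oxy[2-methoxy-4,6-bis(methoxymethoxy)phenyl]methyl}-3-(4-methylpent-3-en-1-yl)-5-phenylcyclohex-2-en-1-ol
Conditions: NaBH4, CeCl3·7H2O, MeOH, −20 °C
Reagents that add atoms: none
Why: Luche reduction should deliver hydride 1,2 to the enone carbonyl without conjugate reduction, and the configuration of the new carbinol is irrelevant because C2 becomes CH2 (the 6S descriptor reflects only a change in CIP priorities).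

**Step 7**
Reactants: 10 (5R,6S)-6-{[tert-butyl(dimethyl)silyl]oxy[2-methoxy-4,6-bis(methoxymethoxy)phenyl]methyl}-3-(4-methylpent-3-en-1-yl)-5-phenylcyclohex-2-en-1-ol
Product: 11 (5R,6S)-6-{[tert-butyl(dimethyl)silyl]oxy[2-methoxy-4,6-bis(methoxymethoxy)phenyl]methyl}-3-(4-methylpent-3-en-1-yl)-5-phenylcyclohex-2-en-1-yl acetate
Conditions: Ac2O, pyridine, DMAP (cat.), CH2Cl2, rt
Reagents that add atoms: acetic anhydride, CC(=O)OC(C)=O
Why: DMAP-catalysed acetylation of the secondary allylic alcohol should install the leaving group needed for ionisation by palladium.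

**Step 8**
Reactants: 11 (5R,6S)-6-{[tert-butyl(dimethyl)silyl]oxy[2-methoxy-4,6-bis(methoxymethoxy)phenyl]methyl}-3-(4-methylpent-3-en-1-yl)-5-phenylcyclohex-2-en-1-yl acetate
Product: 12 tert-butyl{[2-methoxy-4,6-bis(methoxymethoxy)phenyl][(1R,6R)-4-(4-methylpent-3-en-1-yl)-6-phenylcyclohex-3-en-1-yl]methoxy}dimethylsilane
Conditions: Pd(PPh3)4 (5 mol%), NaBH4, DME, rt
Reagents that add atoms: none
Why: Zerovalent palladium should ionise the allylic acetate to a π-allyl complex spanning C2–C3–C4, and borohydride should deliver hydride to the less substituted terminus C2 so that the trisubstituted C3=C4 alkene is kept (palladium-catalysed reductive displacement of an allylic acetate, Tsuji–Trost type), while C1 and C6 lie outside the allyl unit.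

**Step 9**
Reactants: 12 tert-butyl{[2-methoxy-4,6-bis(methoxymethoxy)phenyl][(1R,6R)-4-(4-methylpent-3-en-1-yl)-6-phenylcyclohex-3-en-1-yl]methoxy}dimethylsilane
Product: 13 [2-methoxy-4,6-bis(methoxymethoxy)phenyl][(1R,6R)-4-(4-methylpent-3-en-1-yl)-6-phenylcyclohex-3-en-1-yl]methanol
Conditions: TBAF, THF, rt → 45 °C
Reagents that add atoms: none
Why: Fluoride should cleave the Si–O bond (standard desilylation) while the MOM ethers and both alkenes are inert.

**Step 10**
Reactants: 13 [2-methoxy-4,6-bis(methoxymethoxy)phenyl][(1R,6R)-4-(4-methylpent-3-en-1-yl)-6-phenylcyclohex-3-en-1-yl]methanol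
Product: 14 [2-methoxy-4,6-bis(methoxymethoxy)phenyl][(1R,6R)-4-(4-methylpent-3-en-1-yl)-6-phenylcyclohex-3-en-1-yl]methanone
Conditions: Dess–Martin periodinane, pyridine, CH2Cl2, 0 °C → rt
Reagents that add atoms: none
Why: Dess–Martin oxidation of the secondary benzylic alcohol under buffered conditions should give the aryl ketone, and C1, now α to the ketone, should stay in the trans (diequatorial) configuration, which is the more stable one.

**Step 11**
Reactants: 14 [2-methoxy-4,6-bis(methoxymethoxy)phenyl][(1R,6R)-4-(4-methylpent-3-en-1-yl)-6-phenylcyclohex-3-en-1-yl]methanone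
Product: 15 (2,4-dihydroxy-6-methoxyphenyl)[(1R,6R)-4-(4-methylpent-3-en-1-yl)-6-phenylcyclohex-3-en-1-yl]methanone
Conditions: HCl (3 M aq.), MeOH, 40 °C
Reagents that add atoms: none
Why: Acid-catalysed acetal exchange with methanol should remove both MOM ethers (the ortho one assisted by the carbonyl) at a temperature that spares the trisubstituted alkenes, and acid cannot erode the trans ring configuration because it is the thermodynamic one.

**Compound list**

1 | 5-bromo-2-methylpent-2-ene | CC(C)=CCCBr | starting material
2 | 6-methylhept-5-en-1-yne | C#CCCC=C(C)C | intermediate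
3 | 3-phenylcyclobutanone | O=C1CC(c2ccccc2)C1 | starting material
4 | (5R)-3-(4-methylpent-3-en-1-yl)-5-phenylcyclohex-2-en-1-one | O=C1C=C(CCC=C(C)C)C[C@@H](c2ccccc2)C1 | intermediate
5 | 2,4-dihydroxy-6-methoxybenzaldehyde | COc1cc(O)cc(O)c1C=O | starting material
6 | 2-methoxy-4,6-bis(methoxymethoxy)benzaldehyde | COc1cc(OCOC)cc(OCOC)c1C=O | intermediate
7 | lithium (3R)-5-(4-methylpent-3-en-1-yl)-3-phenylcyclohexa-1,5-dien-1-olate (not isolated) | [Li]OC1=C[C@H](c2ccccc2)CC(CCC=C(C)C)=C1 | intermediate
8 | (5R,6R)-6-{hydroxy[2-methoxy-4,6-bis(methoxymethoxy)phenyl]methyl}-3-(4-methylpent-3-en-1-yl)-5-phenylcyclohex-2-en-1-one, trans on the ring, mixture of carbinol epimers | COc1cc(OCOC)cc(OCOC)c1C(O)[C@@H]1C(=O)C=C(CCC=C(C)C)C[C@H]1c1ccccc1 | intermediate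
9 | (5R,6R)-6-{[tert-butyl(dimethyl)silyl]oxy[2-methoxy-4,6-bis(methoxymethoxy)phenyl]methyl}-3-(4-methylpent-3-en-1-yl)-5-phenylcyclohex-2-en-1-one, mixture at the silyloxy carbon | COc1cc(OCOC)cc(OCOC)c1C(O[Si](C)(C)C(C)(C)C)[C@@H]1C(=O)C=C(CCC=C(C)C)C[C@H]1c1ccccc1 | intermediate
10 | (5R,6S)-6-{[tert-butyl(dimethyl)silyl]oxy[2-methoxy-4,6-bis(methoxymethoxy)phenyl]methyl}-3-(4-methylpent-3-en-1-yl)-5-phenylcyclohex-2-en-1-ol, mixture at C1 and at the silyloxy carbon | COc1cc(OCOC)cc(OCOC)c1C(O[Si](C)(C)C(C)(C)C)[C@@H]1C(O)C=C(CCC=C(C)C)C[C@H]1c1ccccc1 | intermediate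
11 | (5R,6S)-6-{[tert-butyl(dimethyl)silyl]oxy[2-methoxy-4,6-bis(methoxymethoxy)phenyl]methyl}-3-(4-methylpent-3-en-1-yl)-5-phenylcyclohex-2-en-1-yl acetate, mixture at C1 and at the silyloxy carbon | COc1cc(OCOC)cc(OCOC)c1C(O[Si](C)(C)C(C)(C)C)[C@@H]1C(OC(C)=O)C=C(CCC=C(C)C)C[C@H]1c1ccccc1 | intermediate
12 | tert-butyl{[2-methoxy-4,6-bis(methoxymethoxy)phenyl][(1R,6R)-4-(4-methylpent-3-en-1-yl)-6-phenylcyclohex-3-en-1-yl]methoxy}dimethylsilane, mixture at the silyloxy carbon | COc1cc(OCOC)cc(OCOC)c1C(O[Si](C)(C)C(C)(C)C)[C@@H]1CC=C(CCC=C(C)C)C[C@H]1c1ccccc1 | intermediate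
13 | [2-methoxy-4,6-bis(methoxymethoxy)phenyl][(1R,6R)-4-(4-methylpent-3-en-1-yl)-6-phenylcyclohex-3-en-1-yl]methanol, mixture of carbinol epimers | COc1cc(OCOC)cc(OCOC)c1C(O)[C@@H]1CC=C(CCC=C(C)C)C[C@H]1c1ccccc1 | intermediate
14 | [2-methoxy-4,6-bis(methoxymethoxy)phenyl][(1R,6R)-4-(4-methylpent-3-en-1-yl)-6-phenylcyclohex-3-en-1-yl]methanone | COc1cc(OCOC)cc(OCOC)c1C(=O)[C@@H]1CC=C(CCC=C(C)C)C[C@H]1c1ccccc1 | intermediate
15 | (2,4-dihydroxy-6-methoxyphenyl)[(1R,6R)-4-(4-methylpent-3-en-1-yl)-6-phenylcyclohex-3-en-1-yl]methanone | COc1cc(O)cc(O)c1C(=O)[C@@H]1CC=C(CCC=C(C)C)C[C@H]1c1ccccc1 | target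

**Step count and risks**

Total step count: 11. Longest linear sequence: 10 steps (steps 1, 2 and 4 to 11); step 3 is a one-step side branch.

Steps most likely to fail:

1. Step 2. Alkyne oligomerisation or cyclotrimerisation may outrun the cross-coupling, the ligand may discriminate the two enantiotopic acyl–CH2 bonds poorly, or the seven-membered nickelacycle may undergo β-hydride elimination at the benzylic carbon before reductive elimination. The fallback reaches 4 by known chemistry and sets out from bromide 1. Cinnamaldehyde and tert-butyl acetoacetate are joined by iminium-catalysed Michael addition (diarylprolinol silyl ether catalyst of the sense giving the 3R adduct) to tert-butyl (3R)-2-acetyl-5-oxo-3-phenylpentanoate F1. Heating F1 with TsOH in toluene removes the tert-butyl ester, decarboxylates and closes the ring by aldol condensation to (5R)-5-phenylcyclohex-2-en-1-one F2. Bromide 1 is converted with magnesium in THF into (4-methylpent-3-en-1-yl)magnesium bromide F3, which adds in conjugate fashion to F2 with catalytic CuBr·SMe2 and TMSCl at −78 °C to give trimethyl{[(5R)-3-(4-methylpent-3-en-1-yl)-5-phenylcyclohex-1-en-1-yl]oxy}silane F4. Saegusa–Ito oxidation of F4 with Pd(OAc)2 in MeCN places the double bond toward the newly alkylated carbon and returns to the route at 4.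

2. Step 8. Hydride may be delivered to the wrong allyl terminus, moving the ring alkene to C2=C3, or the π-allyl complex may collapse to a diene by β-hydride elimination. The fallback avoids palladium and sets out from allylic alcohol 10. Sulfation with SO3·pyridine in THF gives the pyridinium sulfate monoester of allylic alcohol 10 F5, and LiAlH4 then displaces sulfate directly at C2 (deoxygenation of an allylic alcohol through its sulfate monoester, a method that proceeds without allylic transposition), returning to the route at 12.

3. Step 4. Addition of the lithium dienolate to the hindered, electron-rich aldehyde may be reversible or stall (retro-aldol on warming, proton transfer between aldolate and ketone). The fallback makes the C1–C bond under Lewis acid activation and sets out from 4. The dienolate 7 is trapped with TMSCl as trimethyl{[(3R)-5-(4-methylpent-3-en-1-yl)-3-phenylcyclohexa-1,5-dien-1-yl]oxy}silane F6, and Mukaiyama aldol addition of F6 to 6 with BF3·OEt2 in CH2Cl2 at −78 °C, again anti to phenyl, returns to the route at 8.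

**Further compounds**

F1 | step 2 | tert-butyl (3R)-2-acetyl-5-oxo-3-phenylpentanoate | O=CC[C@@H](c1ccccc1)C(C(C)=O)C(=O)OC(C)(C)C
F2 | step 2 | (5R)-5-phenylcyclohex-2-en-1-one | O=C1C=CC[C@@H](c2ccccc2)C1
F3 | step 2 | (4-methylpent-3-en-1-yl)magnesium bromide | CC(C)=CCC[Mg]Br
F4 | step 2 | trimethyl{[(5R)-3-(4-methylpent-3-en-1-yl)-5-phenylcyclohex-1-en-1-yl]oxy}silane | C[Si](C)(C)OC1=CC(CCC=C(C)C)C[C@@H](c2ccccc2)C1
F5 | step 8 | pyridinium sulfate monoester of allylic alcohol 10 | COc1cc(OCOC)cc(OCOC)c1C(O[Si](C)(C)C(C)(C)C)[C@@H]1C(OS(=O)(=O)[O-])C=C(CCC=C(C)C)C[C@H]1c1ccccc1.c1cc[nH+]cc1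
F6 | step 4 | trimethyl{[(3R)-5-(4-methylpent-3-en-1-yl)-3-phenylcyclohexa-1,5-dien-1-yl]oxy}silane | C[Si](C)(C)OC1=C[C@H](c2ccccc2)CC(CCC=C(C)C)=C1
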